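**Retrosynthetic overview**

1. Numbering and feature: ring B is the 14-membered carbocycle C1–C14 (C1 = lactone O–CH, C14 = the other fusion CH; Me on C3, C7, C11; OAc on C5, C9). Ring A is the lactone O–C1–C14–C15–C16(=O), with exocyclic C17H2 on C15. The plan rests on C14 being the β-carbon of the lactone enoate, bonded to an unfunctionalised methylene C13, with C17 allylic to C14.
2. Last bond C13–C14: a C13 radical from an N-hydroxyphthalimide ester adds to C14 of a 3-(phenylsulfonylmethyl)butenolide and PhSO2• is lost. This closes ring B, sets C14 and leaves C15=C17.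
3. Ring A before that: ring-closing metathesis of the 2-(phenylsulfonylmethyl)acrylate of a C1 vinyl carbinol, itself from catalytic asymmetric vinylation of the C1 enal.
4. Chain C1–C13: two catalytic asymmetric vinylogous Mukaiyama aldols (C8–C9, then C4–C5; they set C9 and C5 and give E-C6=C7 and E-C2=C3) on an enal from Zr-catalysed carboalumination of pent-4-yn-1-ol (E-C10=C11).
5. Order of rings: ring A (step 17), then ring B (step 21).

Key step: step 21

Assumption: the (S,S)-enantiomer of the pentane-1,5-diyl-linked bis(N,N′-dimethyl-1,1′-binaphthyl-2,2′-diamine) phosphoramide catalyst is taken to direct the dienolate to the Si face of a conjugated aldehyde; the sense would be checked by Mosher ester analysis of 10, and the (R,R)-catalyst used in steps 5 and 9 if it proves opposite.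

**Route**

Step 1
Reactants: 1 pent-4-yn-1-ol
Product: 2 tert-butyl(pent-4-yn-1-yloxy)diphenylsilane
Conditions: TBDPSCl, imidazole, DMF, rt
Reagents that add atoms: tert-butyldiphenylsilyl chloride, CC(C)(C)[Si](Cl)(c1ccccc1)c1ccccc1
Why: Imidazole-promoted silylation of a primary alcohol; the TBDPS ether should survive the organoaluminium, Lewis acid and hydride steps and outlast the later TES cleavage.

Step 2
Reactants: 2 tert-butyl(pent-4-yn-1-yloxy)diphenylsilane
Product: 5 (E)-6-(tert-butyldiphenylsilyloxy)-3-methylhex-2-en-1-ol, via alkenyldimethylalane 3 (not isolated), via lithium alkenylalanate 4 (not isolated)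
Conditions: Me3Al (2.5 equiv), Cp2ZrCl2 (0.2 equiv), CH2Cl2, 0 °C to rt; volatiles removed; n-BuLi (1.0 equiv), hexane–THF, 0 °C; (CH2O)n, rt; aq. potassium sodium tartrate
Reagents that add atoms: trimethylaluminium, C[Al](C)C; paraformaldehyde (as formaldehyde), C=O
Why: Zr-catalysed carboalumination (Negishi) adds Me and Al syn across the terminal alkyne with Al on the terminal carbon, which fixes E-C10=C11, and the alanate formed with n-BuLi is hydroxymethylated by formaldehyde with retention of alkene geometry.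

Step 3
Reactants: 5 (E)-6-(tert-butyldiphenylsilyloxy)-3-methylhex-2-en-1-ol
Product: 6 (E)-6-(tert-butyldiphenylsilyloxy)-3-methylhex-2-enal
Conditions: MnO2 (excess), CH2Cl2, rt
Reagents that add atoms: none
Why: MnO2 allylic oxidation stops at the enal and should leave the silyl ether and the alkene geometry untouched.

Step 4
Reactants: 7 methyl 3-methylbut-2-enoate
Product: 9 tert-butyl[(1-methoxy-3-methylbuta-1,3-dien-1-yl)oxy]dimethylsilane, via lithium dienolate 8 (not isolated)
Conditions: LiN(iPr)2, THF, −78 °C; TBSCl, DMPU, −78 °C to rt; distillation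
Reagents that add atoms: tert-butyldimethylsilyl chloride, CC(C)(C)[Si](C)(C)Cl
Why: γ-Deprotonation of the senecioate and O-silylation of the extended enolate give the silyl dienolate (silyl ketene acetal formation); its ketene acetal geometry is of no consequence because no α-stereocentre is formed from it.

Step 5
Reactants: 6 (E)-6-(tert-butyldiphenylsilyloxy)-3-methylhex-2-enal; 9 tert-butyl[(1-methoxy-3-methylbuta-1,3-dien-1-yl)oxy]dimethylsilane
Product: 10 methyl (2E,5S,6E)-10-(tert-butyldiphenylsilyloxy)-5-hydroxy-3,7-dimethyldeca-2,6-dienoate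
Conditions: 9 (1.2 equiv), SiCl4 (1.1 equiv), (S,S)-bisphosphoramide catalyst (5 mol%), iPr2NEt (10 mol%), CH2Cl2, −78 °C; aq. NaHCO3
Reagents that add atoms: none
Why: Catalytic enantioselective vinylogous Mukaiyama aldol with Lewis-base-activated SiCl4: the phosphoramide-bound trichlorosilyl cation activates the enal, the dienolate reacts only at its γ-carbon to form C8–C9 and the E-enoate (C6=C7), and the catalyst is expected to direct attack to the Si face to give the (S)-carbinol at C9.

Step 6
Reactants: 10 methyl (2E,5S,6E)-10-(tert-butyldiphenylsilyloxy)-5-hydroxy-3,7-dimethyldeca-2,6-dienoate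
Product: 11 methyl (2E,5S,6E)-10-(tert-butyldiphenylsilyloxy)-3,7-dimethyl-5-(triethylsilyloxy)deca-2,6-dienoate
Conditions: TESCl, imidazole, DMF, 0 °C
Reagents that add atoms: triethylsilyl chloride, CC[Si](Cl)(CC)CC
Why: Silylation of the secondary allylic alcohol protects C9–OH against the hydride and the Lewis acid of the next steps and can later be removed in the presence of the TBDPS ether.

Step 7
Reactants: 11 methyl (2E,5S,6E)-10-(tert-butyldiphenylsilyloxy)-3,7-dimethyl-5-(triethylsilyloxy)deca-2,6-dienoate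
Product: 12 (2E,5S,6E)-10-(tert-butyldiphenylsilyloxy)-3,7-dimethyl-5-(triethylsilyloxy)deca-2,6-dien-1-ol
Conditions: iBu2AlH (2.5 equiv), CH2Cl2, −78 °C; aq. potassium sodium tartrate
Reagents that add atoms: none
Why: iBu2AlH reduces the enoate 1,2 to the allylic alcohol at low temperature (ester reduction) and should leave both silyl ethers and the alkenes.

Step 8
Reactants: 12 (2E,5S,6E)-10-(tert-butyldiphenylsilyloxy)-3,7-dimethyl-5-(triethylsilyloxy)deca-2,6-dien-1-ol
Product: 13 (2E,5S,6E)-10-(tert-butyldiphenylsilyloxy)-3,7-dimethyl-5-(triethylsilyloxy)deca-2,6-dienal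
Conditions: MnO2 (excess), CH2Cl2, rt
Reagents that add atoms: none
Why: MnO2 allylic oxidation gives the E-enal for the second chain extension without affecting the silyl ethers.

Step 9
Reactants: 13 (2E,5S,6E)-10-(tert-butyldiphenylsilyloxy)-3,7-dimethyl-5-(triethylsilyloxy)deca-2,6-dienal; 9 tert-butyl[(1-methoxy-3-methylbuta-1,3-dien-1-yl)oxy]dimethylsilane
Product: 14 methyl (2E,5S,6E,9S,10E)-14-(tert-butyldiphenylsilyloxy)-5-hydroxy-3,7,11-trimethyl-9-(triethylsilyloxy)tetradeca-2,6,10-trienoate
Conditions: 9 (1.2 equiv), SiCl4 (1.1 equiv), (S,S)-bisphosphoramide catalyst (5 mol%), iPr2NEt (10 mol%), CH2Cl2, −78 °C; aq. NaHCO3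
Reagents that add atoms: none
Why: A second vinylogous Mukaiyama aldol under the same catalyst forms C4–C5 and E-C2=C3, the catalyst again being expected to direct Si-face attack to give (S)-C5 because the existing centre (1,5-related) is too remote to compete.

Step 10
Reactants: 14 methyl (2E,5S,6E,9S,10E)-14-(tert-butyldiphenylsilyloxy)-5-hydroxy-3,7,11-trimethyl-9-(triethylsilyloxy)tetradeca-2,6,10-trienoate
Product: 15 (2E,5S,6E,9S,10E)-14-(tert-butyldiphenylsilyloxy)-3,7,11-trimethyl-9-(triethylsilyloxy)tetradeca-2,6,10-triene-1,5-diol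
Conditions: iBu2AlH (3.5 equiv), CH2Cl2, −78 °C; aq. potassium sodium tartrate
Reagents that add atoms: none
Why: iBu2AlH ester reduction (one equivalent is spent on the free hydroxyl) gives the primary allylic alcohol and should spare the silyl ethers.

Step 11
Reactants: 15 (2E,5S,6E,9S,10E)-14-(tert-butyldiphenylsilyloxy)-3,7,11-trimethyl-9-(triethylsilyloxy)tetradeca-2,6,10-triene-1,5-diol
Product: 16 (2E,5S,6E,9S,10E)-14-(tert-butyldiphenylsilyloxy)-5-hydroxy-3,7,11-trimethyl-9-(triethylsilyloxy)tetradeca-2,6,10-trienal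
Conditions: TEMPO (10 mol%), PhI(OAc)2 (1.1 equiv), CH2Cl2, rt
Reagents that add atoms: none
Why: Oxoammonium oxidation (TEMPO/PhI(OAc)2) is strongly selective for the primary allylic alcohol over the secondary C5–OH, so the enal should form without a protecting step.

Step 12
Reactants: 16 (2E,5S,6E,9S,10E)-14-(tert-butyldiphenylsilyloxy)-5-hydroxy-3,7,11-trimethyl-9-(triethylsilyloxy)tetradeca-2,6,10-trienal
Product: 17 (2E,5S,6E,9S,10E)-14-(tert-butyldiphenylsilyloxy)-5,9-dihydroxy-3,7,11-trimethyltetradeca-2,6,10-trienal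
Conditions: HF·pyridine, pyridine, THF, 0 °C
Reagents that add atoms: none
Why: Buffered HF·pyridine cleaves the secondary TES ether much faster than the primary TBDPS ether (selective desilylation) and does not acetalise or isomerise the E-enal.

Step 13
Reactants: 17 (2E,5S,6E,9S,10E)-14-(tert-butyldiphenylsilyloxy)-5,9-dihydroxy-3,7,11-trimethyltetradeca-2,6,10-trienal
Product: 18 (2E,5S,6E,9S,10E)-14-(tert-butyldiphenylsilyloxy)-3,7,11-trimethyl-1-oxotetradeca-2,6,10-triene-5,9-diyl diacetate
Conditions: Ac2O, pyridine, DMAP (cat.), CH2Cl2, 0 °C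
Reagents that add atoms: acetic anhydride, CC(=O)OC(C)=O
Why: Acylation of the only two free hydroxyls installs both acetates of the target, the low temperature serving to avoid vinylogous β-elimination of the C5 acetate from the enal.

Step 14
Reactants: 18 (2E,5S,6E,9S,10E)-14-(tert-butyldiphenylsilyloxy)-3,7,11-trimethyl-1-oxotetradeca-2,6,10-triene-5,9-diyl diacetate
Product: 19 (3R,4E,7S,8E,11S,12E)-16-(tert-butyldiphenylsilyloxy)-3-hydroxy-5,9,13-trimethylhexadeca-1,4,8,12-tetraene-7,11-diyl diacetate
Conditions: Zn(CH=CH2)2 (2 equiv), (+)-DAIB [(2R)-3-exo-(dimethylamino)isoborneol, 10 mol%], toluene, −20 to 0 °C; aq. NH4Cl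
Reagents that add atoms: divinylzinc, C=C[Zn]C=C
Why: Amino-alcohol-catalysed enantioselective organozinc addition: the (+)-DAIB–zinc complex should transfer a vinyl group to the Re face of the enal (the mirror image of the Si-face delivery by (−)-DAIB), giving the (R)-carbinol that becomes C1, and a dialkenylzinc does not attack acetates.

Step 15
Reactants: 20 2-(bromomethyl)acrylic acid
Product: 21 2-(phenylsulfonylmethyl)acrylic acid
Conditions: PhSO2Na (2.2 equiv), MeOH, reflux; aq. HCl
Reagents that add atoms: sodium benzenesulfinate, [Na+].[O-]S(=O)c1ccccc1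
Why: S-Alkylation of the sulfinate by the allylic bromide (SN2, or SN2′ which gives the same constitution) delivers the allyl sulfone directly at the acid oxidation level.

Step 16
Reactants: 19 (3R,4E,7S,8E,11S,12E)-16-(tert-butyldiphenylsilyloxy)-3-hydroxy-5,9,13-trimethylhexadeca-1,4,8,12-tetraene-7,11-diyl diacetate; 21 2-(phenylsulfonylmethyl)acrylic acid
Product: 22 (3R,4E,7S,8E,11S,12E)-7,11-diacetoxy-16-(tert-butyldiphenylsilyloxy)-5,9,13-trimethylhexadeca-1,4,8,12-tetraen-3-yl 2-(phenylsulfonylmethyl)acrylate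
Conditions: 21 (1.5 equiv), iPrN=C=NiPr (1.5 equiv), DMAP (10 mol%), CH2Cl2, 0 °C
Reagents that add atoms: none
Why: Steglich esterification acylates the acid-labile bis-allylic alcohol under near-neutral conditions without ionising it, so the C1 configuration is kept.

Step 17
Reactants: 22 (3R,4E,7S,8E,11S,12E)-7,11-diacetoxy-16-(tert-butyldiphenylsilyloxy)-5,9,13-trimethylhexadeca-1,4,8,12-tetraen-3-yl 2-(phenylsulfonylmethyl)acrylate
Product: 23 (5S)-5-[(1E,4S,5E,8S,9E)-4,8-diacetoxy-13-(tert-butyldiphenylsilyloxy)-2,6,10-trimethyltrideca-1,5,9-trien-1-yl]-3-(phenylsulfonylmethyl)furan-2(5H)-one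
Conditions: second-generation Hoveyda–Grubbs catalyst (10 mol%), 1,4-benzoquinone (20 mol%), toluene (5 mM), 70 °C, argon sparge
Reagents that add atoms: none
Why: Ring-closing metathesis: the Ru alkylidene loads on the monosubstituted vinyl group and closes onto the 1,1-disubstituted acrylate, the known way from 2-substituted acrylates of allylic alcohols to 3-substituted butenolides (ring A), while the trisubstituted alkenes, acetates and sulfone should be inert.

Step 18
Reactants: 23 (5S)-5-[(1E,4S,5E,8S,9E)-4,8-diacetoxy-13-(tert-butyldiphenylsilyloxy)-2,6,10-trimethyltrideca-1,5,9-trien-1-yl]-3-(phenylsulfonylmethyl)furan-2(5H)-one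
Product: 24 (5S)-5-[(1E,4S,5E,8S,9E)-4,8-diacetoxy-13-hydroxy-2,6,10-trimethyltrideca-1,5,9-trien-1-yl]-3-(phenylsulfonylmethyl)furan-2(5H)-one
Conditions: HF·pyridine (excess), THF, 0 °C to rt
Reagents that add atoms: none
Why: Fluoride desilylation under acidic rather than basic conditions frees the primary alcohol without deprotonating the butenolide at C1 or the allyl sulfone and without cleaving the acetates.

Step 19
Reactants: 24 (5S)-5-[(1E,4S,5E,8S,9E)-4,8-diacetoxy-13-hydroxy-2,6,10-trimethyltrideca-1,5,9-trien-1-yl]-3-(phenylsulfonylmethyl)furan-2(5H)-one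
Product: 25 (4E,6S,8E,10S,12E)-6,10-diacetoxy-4,8,12-trimethyl-13-[(2S)-5-oxo-4-(phenylsulfonylmethyl)-2,5-dihydrofuran-2-yl]trideca-4,8,12-trienoic acid
Conditions: TEMPO (20 mol%), PhI(OAc)2 (2.5 equiv), MeCN–H2O 1:1, rt
Reagents that add atoms: water, O
Why: Oxoammonium oxidation in aqueous acetonitrile takes the primary alcohol through the aldehyde hydrate to the acid under neutral to weakly acidic conditions that alkenes, acetates and the butenolide tolerate.

Step 20
Reactants: 25 (4E,6S,8E,10S,12E)-6,10-diacetoxy-4,8,12-trimethyl-13-[(2S)-5-oxo-4-(phenylsulfonylmethyl)-2,5-dihydrofuran-2-yl]trideca-4,8,12-trienoic acid; 26 N-hydroxyphthalimide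
Product: 27 1,3-dioxoisoindolin-2-yl (4E,6S,8E,10S,12E)-6,10-diacetoxy-4,8,12-trimethyl-13-[(2S)-5-oxo-4-(phenylsulfonylmethyl)-2,5-dihydrofuran-2-yl]trideca-4,8,12-trienoate
Conditions: 26 (1.1 equiv), iPrN=C=NiPr (1.1 equiv), CH2Cl2, 0 °C to rt, no amine base; rapid filtration through silica
Reagents that add atoms: none
Why: Carbodiimide coupling of the acid with the acidic N-hydroxy imide (active ester formation) needs no amine, so neither the C1–H of the butenolide nor the allyl sulfone meets a base or a nucleophilic catalyst.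

Step 21
Reactants: 27 1,3-dioxoisoindolin-2-yl (4E,6S,8E,10S,12E)-6,10-diacetoxy-4,8,12-trimethyl-13-[(2S)-5-oxo-4-(phenylsulfonylmethyl)-2,5-dihydrofuran-2-yl]trideca-4,8,12-trienoate
Product: 28 the target, the trans-fused α-methylene-γ-butyrolactone (1S,5S,9S,14R in the numbering of the overview) with 2E,6E,10E alkenes and acetates at C5 and C9
Conditions: undivided cell, Zn anode, reticulated vitreous carbon cathode, nBu4NPF6 (0.1 M), MeCN, 0 °C, constant current held at the first reduction wave of 27 (about 2.2 F/mol); 27 added by syringe pump over 10 h (stationary concentration below 1 mM); aq. NH4Cl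
Reagents that add atoms: none
Why: Proposed new method: one-electron reduction of the N-acyloxyphthalimide at the cathode should give a radical anion that breaks down to phthalimide anion, CO2 and the nucleophilic primary C13 radical, which adds to the electron-poor β-carbon C14 of the butenolide (14-exo-trig closure of ring B), after which the tertiary C15 radical expels PhSO2• by β-scission, making the closure irreversible and leaving C15=C17, and the sulfonyl radical is reduced to sulfinate (two electrons per molecule overall). The closest known reaction types are electroreductive decarboxylative Giese additions of N-hydroxyphthalimide esters, radical macrocyclisations onto enoates, and radical allylation by addition–fragmentation of allyl sulfones; their union in a macrocyclisation onto a 3-(sulfonylmethyl)butenolide is untested. The new stereocentre C14 is set by the face of the butenolide that the tether reaches: attack anti to the C1 substituent is the normal preference of γ-substituted butenolides, and the twelve-atom tether stiffened by three E-alkenes is expected, as a prediction only, to leave C1 on one face and return to C14 on the other, giving the trans fusion (14R). Chemoselectivity rests on the phthalimide ester being reduced at a less negative potential than the butenolide, the aryl sulfone or the product, and on the absence of base, hydride or low-valent metal that would touch the allylic acetates. The only alkene near C13 is C10=C11, where 3-exo attack is reversible and constitutionally degenerate; low temperature, a poor hydrogen-donor solvent and slow feeding should keep that path, hydrogen abstraction and intermolecular addition below the ring closure.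

**Compound list**

1 | pent-4-yn-1-ol | C#CCCCO | starting material
2 | tert-butyl(pent-4-yn-1-yloxy)diphenylsilane | C#CCCCO[Si](c1ccccc1)(c1ccccc1)C(C)(C)C | intermediate
3 | [(E)-5-(tert-butyldiphenylsilyloxy)-2-methylpent-1-en-1-yl]dimethylalane | C[Al](C)/C=C(\C)CCCO[Si](c1ccccc1)(c1ccccc1)C(C)(C)C | intermediate
4 | lithium butyl[(E)-5-(tert-butyldiphenylsilyloxy)-2-methylpent-1-en-1-yl]dimethylalanate | [Li+].CCCC[Al-](C)(C)/C=C(\C)CCCO[Si](c1ccccc1)(c1ccccc1)C(C)(C)C | intermediate
5 | (E)-6-(tert-butyldiphenylsilyloxy)-3-methylhex-2-en-1-ol | OC/C=C(\C)CCCO[Si](c1ccccc1)(c1ccccc1)C(C)(C)C | intermediate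
6 | (E)-6-(tert-butyldiphenylsilyloxy)-3-methylhex-2-enal | O=C/C=C(\C)CCCO[Si](c1ccccc1)(c1ccccc1)C(C)(C)C | intermediate
7 | methyl 3-methylbut-2-enoate | COC(=O)C=C(C)C | starting material
8 | lithium 1-methoxy-3-methylbuta-1,3-dien-1-olate | [Li+].[O-]C(OC)=CC(C)=C | intermediate
9 | tert-butyl[(1-methoxy-3-methylbuta-1,3-dien-1-yl)oxy]dimethylsilane | C=C(C)C=C(OC)O[Si](C)(C)C(C)(C)C | intermediate
10 | methyl (2E,5S,6E)-10-(tert-butyldiphenylsilyloxy)-5-hydroxy-3,7-dimethyldeca-2,6-dienoate | COC(=O)/C=C(\C)C[C@H](O)/C=C(\C)CCCO[Si](c1ccccc1)(c1ccccc1)C(C)(C)C | intermediate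
11 | methyl (2E,5S,6E)-10-(tert-butyldiphenylsilyloxy)-3,7-dimethyl-5-(triethylsilyloxy)deca-2,6-dienoate | COC(=O)/C=C(\C)C[C@H](O[Si](CC)(CC)CC)/C=C(\C)CCCO[Si](c1ccccc1)(c1ccccc1)C(C)(C)C | intermediate
12 | (2E,5S,6E)-10-(tert-butyldiphenylsilyloxy)-3,7-dimethyl-5-(triethylsilyloxy)deca-2,6-dien-1-ol | OC/C=C(\C)C[C@H](O[Si](CC)(CC)CC)/C=C(\C)CCCO[Si](c1ccccc1)(c1ccccc1)C(C)(C)C | intermediate
13 | (2E,5S,6E)-10-(tert-butyldiphenylsilyloxy)-3,7-dimethyl-5-(triethylsilyloxy)deca-2,6-dienal | O=C/C=C(\C)C[C@H](O[Si](CC)(CC)CC)/C=C(\C)CCCO[Si](c1ccccc1)(c1ccccc1)C(C)(C)C | intermediate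
14 | methyl (2E,5S,6E,9S,10E)-14-(tert-butyldiphenylsilyloxy)-5-hydroxy-3,7,11-trimethyl-9-(triethylsilyloxy)tetradeca-2,6,10-trienoate | COC(=O)/C=C(\C)C[C@H](O)/C=C(\C)C[C@H](O[Si](CC)(CC)CC)/C=C(\C)CCCO[Si](c1ccccc1)(c1ccccc1)C(C)(C)C | intermediate
15 | (2E,5S,6E,9S,10E)-14-(tert-butyldiphenylsilyloxy)-3,7,11-trimethyl-9-(triethylsilyloxy)tetradeca-2,6,10-triene-1,5-diol | OC/C=C(\C)C[C@H](O)/C=C(\C)C[C@H](O[Si](CC)(CC)CC)/C=C(\C)CCCO[Si](c1ccccc1)(c1ccccc1)C(C)(C)C | intermediate
16 | (2E,5S,6E,9S,10E)-14-(tert-butyldiphenylsilyloxy)-5-hydroxy-3,7,11-trimethyl-9-(triethylsilyloxy)tetradeca-2,6,10-trienal | O=C/C=C(\C)C[C@H](O)/C=C(\C)C[C@H](O[Si](CC)(CC)CC)/C=C(\C)CCCO[Si](c1ccccc1)(c1ccccc1)C(C)(C)C | intermediate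
17 | (2E,5S,6E,9S,10E)-14-(tert-butyldiphenylsilyloxy)-5,9-dihydroxy-3,7,11-trimethyltetradeca-2,6,10-trienal | O=C/C=C(\C)C[C@H](O)/C=C(\C)C[C@H](O)/C=C(\C)CCCO[Si](c1ccccc1)(c1ccccc1)C(C)(C)C | intermediate
18 | (2E,5S,6E,9S,10E)-14-(tert-butyldiphenylsilyloxy)-3,7,11-trimethyl-1-oxotetradeca-2,6,10-triene-5,9-diyl diacetate | O=C/C=C(\C)C[C@H](OC(C)=O)/C=C(\C)C[C@H](OC(C)=O)/C=C(\C)CCCO[Si](c1ccccc1)(c1ccccc1)C(C)(C)C | intermediate
19 | (3R,4E,7S,8E,11S,12E)-16-(tert-butyldiphenylsilyloxy)-3-hydroxy-5,9,13-trimethylhexadeca-1,4,8,12-tetraene-7,11-diyl diacetate | C=C[C@@H](O)/C=C(\C)C[C@H](OC(C)=O)/C=C(\C)C[C@H](OC(C)=O)/C=C(\C)CCCO[Si](c1ccccc1)(c1ccccc1)C(C)(C)C | intermediate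
20 | 2-(bromomethyl)acrylic acid | C=C(CBr)C(=O)O | starting material
21 | 2-(phenylsulfonylmethyl)acrylic acid | C=C(CS(=O)(=O)c1ccccc1)C(=O)O | intermediate
22 | (3R,4E,7S,8E,11S,12E)-7,11-diacetoxy-16-(tert-butyldiphenylsilyloxy)-5,9,13-trimethylhexadeca-1,4,8,12-tetraen-3-yl 2-(phenylsulfonylmethyl)acrylate | C=C[C@@H](OC(=O)C(=C)CS(=O)(=O)c1ccccc1)/C=C(\C)C[C@H](OC(C)=O)/C=C(\C)C[C@H](OC(C)=O)/C=C(\C)CCCO[Si](c1ccccc1)(c1ccccc1)C(C)(C)C | intermediate
23 | (5S)-5-[(1E,4S,5E,8S,9E)-4,8-diacetoxy-13-(tert-butyldiphenylsilyloxy)-2,6,10-trimethyltrideca-1,5,9-trien-1-yl]-3-(phenylsulfonylmethyl)furan-2(5H)-one | O=C1O[C@@H](/C=C(\C)C[C@H](OC(C)=O)/C=C(\C)C[C@H](OC(C)=O)/C=C(\C)CCCO[Si](c2ccccc2)(c2ccccc2)C(C)(C)C)C=C1CS(=O)(=O)c1ccccc1 | intermediate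
24 | (5S)-5-[(1E,4S,5E,8S,9E)-4,8-diacetoxy-13-hydroxy-2,6,10-trimethyltrideca-1,5,9-trien-1-yl]-3-(phenylsulfonylmethyl)furan-2(5H)-one | O=C1O[C@@H](/C=C(\C)C[C@H](OC(C)=O)/C=C(\C)C[C@H](OC(C)=O)/C=C(\C)CCCO)C=C1CS(=O)(=O)c1ccccc1 | intermediate
25 | (4E,6S,8E,10S,12E)-6,10-diacetoxy-4,8,12-trimethyl-13-[(2S)-5-oxo-4-(phenylsulfonylmethyl)-2,5-dihydrofuran-2-yl]trideca-4,8,12-trienoic acid | O=C1O[C@@H](/C=C(\C)C[C@H](OC(C)=O)/C=C(\C)C[C@H](OC(C)=O)/C=C(\C)CCC(=O)O)C=C1CS(=O)(=O)c1ccccc1 | intermediate
26 | N-hydroxyphthalimide | O=C1c2ccccc2C(=O)N1O | starting material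
27 | 1,3-dioxoisoindolin-2-yl (4E,6S,8E,10S,12E)-6,10-diacetoxy-4,8,12-trimethyl-13-[(2S)-5-oxo-4-(phenylsulfonylmethyl)-2,5-dihydrofuran-2-yl]trideca-4,8,12-trienoate | O=C1O[C@@H](/C=C(\C)C[C@H](OC(C)=O)/C=C(\C)C[C@H](OC(C)=O)/C=C(\C)CCC(=O)ON2C(=O)c3ccccc3C2=O)C=C1CS(=O)(=O)c1ccccc1 | intermediate
28 | CID11069750, trans-fused α-methylene-γ-butyrolactone on the 14-membered triene diacetate (1S,5S,9S,14R in the numbering of the overview) | C=C1C(=O)O[C@H]2/C=C(\C)C[C@H](OC(C)=O)/C=C(\C)C[C@H](OC(C)=O)/C=C(\C)CC[C@H]12 | target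

**Step count and risks**

Total step count: 21. Longest linear sequence: 19 steps (steps 1–3, 5–14, 16–21).

Steps most likely to fail:

1. Step 21 (Proposed new method). The C13 radical may be quenched by hydrogen abstraction or over-reduced at the cathode before the slow 14-membered closure, or it may add to a second molecule or to the product. It may also reach C14 on the face syn to the C1 side chain and give the cis-fused epimer. Reversible 3-exo closure onto C10=C11 may erode that alkene's geometry. Sulfinate or phthalimide anion may add to the methylene lactone.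

2. Step 17. Slow turnover at the hindered, sulfonylmethyl-bearing 1,1-disubstituted acrylate may let the Ru alkylidene on the vinyl group dimerise the substrate, or let the catalyst decay to hydride species that migrate alkenes.
   Fallback, from 19 back to 23: ring closure on an unsubstituted acrylate, with the sulfonylmethyl group installed afterwards. 19 is acylated with acryloyl chloride and iPr2NEt to the acrylate F1. Second-generation Grubbs catalyst closes it to the 3-unsubstituted butenolide F2. Morita–Baylis–Hillman hydroxymethylation with aqueous formaldehyde and PBu3 gives the 3-(hydroxymethyl)butenolide F3. CBr4/PPh3 gives the 3-(bromomethyl)butenolide F4, and PhSO2Na in DMF displaces bromide to give 23; any SN2′ isomer should equilibrate to 23 through reversible sulfinate addition–elimination.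

3. Step 14. Vinyl transfer to the deactivated β,β-disubstituted enal may be slow enough for uncatalysed background addition to erode the facial selectivity at C1, and the basic zinc alkoxide may trigger loss of the C5 acetate.
   Fallback, from 18 back to 19: alkynylation, then semi-reduction. Zinc-alkynylide addition of trimethylsilylacetylene to 18 with Me2Zn and the ProPhenol ligand enantiomer chosen for Re-face delivery (a method suited to conjugated aldehydes) gives the silylated propargylic alcohol F5. AgNO3 in aqueous acetone removes the C-silyl group without touching the acetates to give the terminal propargylic alcohol F6. Semi-hydrogenation (H2, Pd/CaCO3 poisoned with Pb(OAc)2, quinoline) gives 19.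

**Further compounds**

F1 | step 17 | acrylate of 19 | C=C[C@@H](OC(=O)C=C)/C=C(\C)C[C@H](OC(C)=O)/C=C(\C)C[C@H](OC(C)=O)/C=C(\C)CCCO[Si](c1ccccc1)(c1ccccc1)C(C)(C)C
F2 | step 17 | 3-unsubstituted butenolide (analogue of 23 without the sulfonylmethyl group) | O=C1O[C@@H](/C=C(\C)C[C@H](OC(C)=O)/C=C(\C)C[C@H](OC(C)=O)/C=C(\C)CCCO[Si](c2ccccc2)(c2ccccc2)C(C)(C)C)C=C1
F3 | step 17 | 3-(hydroxymethyl)butenolide | O=C1O[C@@H](/C=C(\C)C[C@H](OC(C)=O)/C=C(\C)C[C@H](OC(C)=O)/C=C(\C)CCCO[Si](c2ccccc2)(c2ccccc2)C(C)(C)C)C=C1CO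
F4 | step 17 | 3-(bromomethyl)butenolide | O=C1O[C@@H](/C=C(\C)C[C@H](OC(C)=O)/C=C(\C)C[C@H](OC(C)=O)/C=C(\C)CCCO[Si](c2ccccc2)(c2ccccc2)C(C)(C)C)C=C1CBr
F5 | step 14 | trimethylsilyl-alkynyl carbinol from 18 | C[Si](C)(C)C#C[C@@H](O)/C=C(\C)C[C@H](OC(C)=O)/C=C(\C)C[C@H](OC(C)=O)/C=C(\C)CCCO[Si](c1ccccc1)(c1ccccc1)C(C)(C)C
F6 | step 14 | terminal propargylic alcohol | C#C[C@@H](O)/C=C(\C)C[C@H](OC(C)=O)/C=C(\C)C[C@H](OC(C)=O)/C=C(\C)CCCO[Si](c1ccccc1)(c1ccccc1)C(C)(C)C
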